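4 questions stand on the oak flask, and the examination takes them in turn once the papers are on the table.

| flask | solid substrate | free enzyme | temperature | remark | time |
|---|---|---|---|---|---|
| oak | 0.050 M | 0.1 mol% | 5 °C | the very flask that is asked about, followed so far |  |
| birch | 0.050 M | 0.15 mol% | 5 °C | run made earlier |  |
| flask | 0.050 M | 0.1 mol% | 5 °C |  | 2.0 d |

- oak (time / h: target / %): 3.00: 25.2; 8.00: 55.4; 15.0: 44.7; 40.0: 45.5
- birch (time / h: target / %): 0.833: 11.0; 2.00: 18.8; 2.50: 23.9; 4.00: 33.4

(scatter of a reading: 1 percentage point)

- target, in percent of the solid substrate first charged, at 2.0 d
- what to do for the largest gain in target; "none" if nothing gains more than 2 percentage points (gamma / alpha / delta / epsilon / none)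
- target present, with what was taken out counted in, in percent of the solid substrate first charged, after alpha
- target present, with what was taken out counted in, in percent of the solid substrate first charged, after delta

- gamma: at 2.0 d raise the temperature by 20 K, then wait 15 h
- alpha: at 2.0 d take out 90% of the target then present, then wait 15 h
- delta: change nothing and wait 15 h more
- epsilon: at 2.0 d add free enzyme, 100% of the amount charged, then wait 15 h

- solid substrate is a solid; its amount is given per volume of the solution
- what is taken out of target is counted as made
- the earlier runs were read with a standard deviation of 1 percentage point
- at the start none of the solid substrate is in solution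
- the earlier runs do not show what temperature does; that part of a forecast is a guess
- additions bring no volume worth counting

*What do the oak readings show?* Target climbs to 55.4% at 8.00 h, then reads 44.7% at 15.0 h and 45.5% at 40.0 h. Those last two differ by 0.8 percentage points, less than the scatter of 1 point, so I take their mean, 45.1%, as the plateau share.

*Could the high reading be a slip?* I think not, because it stands 10 points above the plateau, far more than the scatter. Nothing was taken out of the flask, so target must have passed into a partner that this column does not show, and the flat tail suggests a balance between the two.

*How fast does that balance return?* The excess shrinks from 10 points to below the scatter within 7.00 h. That is about 2.33 lifetimes or more, so from these scattered readings I estimate the rebalancing lifetime, the relaxation time in which a gap to the plateau shrinks by a factor e, at 3.00 h or shorter.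

*So what stands at 2.0 d?* In the oak flask that time is 16.0 such lifetimes or more, so I expect 45.1% and no gain from waiting.

*And taking target out, where is the weak spot?* The further wait must be long enough. It is 5.00 lifetimes, which is ample. Removal banks 40.6%, and the remainder returns to the same share, for a total of 67.4%, a gain of 22 points. This assumes the charge has dissolved, as the flat tail suggests.

*And heating?* The readings do not show temperature, so I commit to removal and leave that option a guess.

The forecast gave 45.2% now, 45.3% after waiting, 67% after removal and the choice alpha, saying “removal looks best”.

The flask gives 45.5% now, 45.5% after waiting and 67.8% after removal, which gains 22 points. Added free enzyme gains 0 points. The best choice is gamma, at 46 points.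

    target ⇌ isomer of the product (K = 1.20, k = 0.300 h⁻¹, Ea = 95.0 kJ mol⁻¹, ΔH = −90.0 kJ mol⁻¹)
    free enzyme → unfolded enzyme (k = 0.0100 h⁻¹, Ea = 201 kJ mol⁻¹)
    solid substrate ⇌ starting material, rate k3*(cs3 - [starting material]) while solid is left; crystals form when [starting material] > cs3 (solubility = 17.0 mM, k = 0.360 h⁻¹)
    starting material + free enzyme → target + free enzyme, rate k4*[starting material]*[free enzyme]/(1 + ([starting material]/Km4) + ([starting material]/Ksi4)^2) (9.40 mM, 8.20 mM, k = 12000 M⁻¹ s⁻¹, Ea = 26.0 kJ mol⁻¹)
    (constants at 5 °C)

In the oak flask the dissolving of the solid substrate has 100% of its turnover up to the asked time behind it by 9.60 h, and the stretch from there to 48.0 h is far longer than my estimate of the rebalancing lifetime, 12.8 such lifetimes or more, with target at 45.5% beside 54.5% of isomer of the product. The same flask left until 480 h, 160 such lifetimes or more, has free enzyme down to 0.823% of the catalyst charged and target at 45.5%.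

The data are calculated from invented constants; scatter was added.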